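**Retrosynthetic overview**
1. Ring A is the 3-hydroxyphenyl ring and ring C the 4-hydroxyphenyl ring. Ring B is the central arene: C1 carries CH2CH2–ring A, C2 carries CH2–ring C, C3 and C5 carry OMe, C4 and C6 carry H. Target 12 comes from 11 by removal of two benzyl ethers.
2. 11 comes from dione 9: the meta C3/C5 dimethoxy pair of ring B is the dehydrogenated, O-methylated form of a cyclohexane-1,3-dione.
3. Feature used: ring C–CH2–C2–C3–C4 is the intact carbon chain of 4-(4-hydroxyphenyl)butan-2-one, and C5–C6–C1–CH2CH2–ring A is that of a 5-arylpent-2-enoate. So 9 is cut at C2–C1 (Michael) and C4–C5 (Claisen) into ketone 2 and enoate 7.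
4. 2 comes from raspberry ketone 1. 7 comes from aldehyde 5 and phosphonate 6 (Horner–Wadsworth–Emmons), and 5 from acid 3.
5. Ring order: rings A and C are bought. Ring B is the only ring built (step 5) and is made aromatic afterwards (step 6).

Key step: step 5

Assumption: the target has no stereocentre, so dione 9 is made and used as a racemate and its relative configuration has no bearing on the final product.

**Step 1**
Reactants: 1 4-(4-hydroxyphenyl)butan-2-one
Product: 2 4-(4-benzyloxyphenyl)butan-2-one
Conditions: BnBr (1.1 equiv), K2CO3, DMF, rt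
Reagents that add atoms: benzyl bromide, BrCc1ccccc1
Why: Williamson ether synthesis, in which the phenoxide formed by K2CO3 displaces bromide in an SN2 reaction while carbonate is too weak a base to alkylate the ketone at carbon.

**Step 2**
Reactants: 3 3-(3-hydroxyphenyl)propanoic acid
Product: 4 benzyl 3-(3-benzyloxyphenyl)propanoate
Conditions: BnBr (2.2 equiv), K2CO3, DMF, 60 °C
Reagents that add atoms: benzyl bromide, BrCc1ccccc1
Why: Williamson etherification of the phenoxide and SN2 O-alkylation of the carboxylate run in the same flask, which masks the phenol and turns the acid into an ester fit for partial reduction.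

**Step 3**
Reactants: 4 benzyl 3-(3-benzyloxyphenyl)propanoate
Product: 5 3-(3-benzyloxyphenyl)propanal
Conditions: i-Bu2AlH (1.05 equiv), CH2Cl2, −78 °C; then aq. potassium sodium tartrate (KNaC4H4O6)
Reagents that add atoms: none
Why: Partial reduction of an ester with i-Bu2AlH, in which only one hydride is delivered at −78 °C and the carbonyl group is released on the aqueous quench after the remaining hydride is destroyed, the aryl benzyl ether being inert.

**Step 4**
Reactants: 5 3-(3-benzyloxyphenyl)propanal; 6 triethyl phosphonoacetate
Product: 7 ethyl (E)-5-(3-benzyloxyphenyl)pent-2-enoate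
Conditions: NaH, THF, 0 °C to rt
Reagents that add atoms: none
Why: Horner–Wadsworth–Emmons olefination, in which the stabilised phosphonate anion adds reversibly to the unhindered aliphatic aldehyde and loses diethyl phosphate through the less crowded arrangement, which should give the (E)-enoate.

**Step 5**
Reactants: 2 4-(4-benzyloxyphenyl)butan-2-one; 7 ethyl (E)-5-(3-benzyloxyphenyl)pent-2-enoate
Product: 9 rac-(4S,5R)-4-(4-benzyloxybenzyl)-5-[2-(3-benzyloxyphenyl)ethyl]cyclohexane-1,3-dione (trans), via open-chain keto ester 8 (not isolated)
Conditions: 2 (1.3 equiv), KOt-Bu (1.2 equiv), THF, 0 °C, 30 min; slow addition of 7, 0 °C to rt; then 1 M HCl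
Reagents that add atoms: none
Why: KOt-Bu and a small excess of 2 keep the two enolates of the ketone in equilibrium, and the more substituted, methylene-side enolate adds in conjugate fashion to the β-carbon of 7, which forms the C2–C1 bond of ring B and gives keto ester 8. Proton transfer then produces the methyl-side enolate of 8, which attacks the ester carbonyl and expels ethoxide (intramolecular Claisen condensation) to form C4–C5, and deprotonation of the acidic dione to its delocalised potassium enolate drives the sequence forward. The closest known reaction type is the consecutive Michael–Claisen [3+3] annulation of alkyl methyl ketones with α,β-unsaturated esters under KOt-Bu or NaH, which delivers 4-substituted cyclohexane-1,3-diones. The one ring formed closes in the 6-(enolendo)-exo-trig mode, a favoured geometry, whereas closure from the tertiary α-carbon of 8 would need a four-membered ring and does not compete. The stereocentre at C5 of 9 arises in the reversible Michael step and the one at C4 stays epimerisable next to the C3 carbonyl, so both are under thermodynamic substrate control and should settle with the two side chains trans and diequatorial; step 6 erases both centres, so any cis isomer can be carried forward. The selectivity needed is regiochemical, Michael addition from CH2 and acylation from CH3, and three things secure it: 2 offers only these two α-positions, the alkyl-substituted enolate is the more stable and more nucleophilic one under equilibrating conditions, and slow addition of 7 to the preformed enolate keeps base away from the γ-hydrogens of the enoate.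

**Step 6**
Reactants: 9 rac-trans-4-(4-benzyloxybenzyl)-5-[2-(3-benzyloxyphenyl)ethyl]cyclohexane-1,3-dione
Product: 11 1-[2-(3-benzyloxyphenyl)ethyl]-2-(4-benzyloxybenzyl)-3,5-dimethoxybenzene, via methyl enol ether 10 (not isolated)
Conditions: I2 (2 equiv), MeOH, reflux; then aq. Na2S2O3
Reagents that add atoms: methanol, CO
Why: Iodine–methanol oxidative aromatisation, known for cyclohexenones and cyclohexane-1,3-diones, in which acid-catalysed exchange of both carbonyl oxygens for methoxy by way of 10, ring iodination and loss of HI remove two ring hydrogens and both stereocentres, while benzyl aryl ethers should tolerate the dilute HI in methanol.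

**Step 7**
Reactants: 11 1-[2-(3-benzyloxyphenyl)ethyl]-2-(4-benzyloxybenzyl)-3,5-dimethoxybenzene
Product: 12 Gymcononopin D, 3-{2-[2-(4-hydroxybenzyl)-3,5-dimethoxyphenyl]ethyl}phenol
Conditions: H2 (1 atm), Pd/C (10 wt% palladium on carbon), EtOAc–MeOH, rt
Reagents that add atoms: none
Why: Catalytic hydrogenolysis of benzyl aryl ethers cleaves only the two O–CH2Ph bonds, since the diarylmethane and bibenzyl C–C bonds and the methyl ethers are inert at room temperature and atmospheric pressure.

**Compound list**
1 | 4-(4-hydroxyphenyl)butan-2-one (raspberry ketone) | CC(=O)CCc1ccc(O)cc1 | starting material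
2 | 4-(4-benzyloxyphenyl)butan-2-one | CC(=O)CCc1ccc(OCc2ccccc2)cc1 | intermediate
3 | 3-(3-hydroxyphenyl)propanoic acid | OC(=O)CCc1cccc(O)c1 | starting material
4 | benzyl 3-(3-benzyloxyphenyl)propanoate | O=C(CCc1cccc(OCc2ccccc2)c1)OCc1ccccc1 | intermediate
5 | 3-(3-benzyloxyphenyl)propanal | O=CCCc1cccc(OCc2ccccc2)c1 | intermediate
6 | triethyl phosphonoacetate | CCOC(=O)CP(=O)(OCC)OCC | starting material
7 | ethyl (E)-5-(3-benzyloxyphenyl)pent-2-enoate | CCOC(=O)/C=C/CCc1cccc(OCc2ccccc2)c1 | intermediate
8 | ethyl 3-[2-(3-benzyloxyphenyl)ethyl]-4-(4-benzyloxybenzyl)-5-oxohexanoate (equilibrating diastereomers, not isolated) | CCOC(=O)CC(CCc1cccc(OCc2ccccc2)c1)C(Cc1ccc(OCc2ccccc2)cc1)C(C)=O | intermediate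
9 | rac-(4S,5R)-4-(4-benzyloxybenzyl)-5-[2-(3-benzyloxyphenyl)ethyl]cyclohexane-1,3-dione (trans, one enantiomer drawn) | O=C1CC(=O)[C@@H](Cc2ccc(OCc3ccccc3)cc2)[C@H](CCc2cccc(OCc3ccccc3)c2)C1 | intermediate
10 | rac-trans-6-(4-benzyloxybenzyl)-5-[2-(3-benzyloxyphenyl)ethyl]-3-methoxycyclohex-2-en-1-one (one enantiomer drawn, not isolated) | COC1=CC(=O)[C@@H](Cc2ccc(OCc3ccccc3)cc2)[C@H](CCc2cccc(OCc3ccccc3)c2)C1 | intermediate
11 | 1-[2-(3-benzyloxyphenyl)ethyl]-2-(4-benzyloxybenzyl)-3,5-dimethoxybenzene | COc1cc(CCc2cccc(OCc3ccccc3)c2)c(Cc2ccc(OCc3ccccc3)cc2)c(OC)c1 | intermediate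
12 | Gymcononopin D (achiral) | COc1cc(CCc2cccc(O)c2)c(Cc2ccc(O)cc2)c(OC)c1 | target

**Total step count:** 7
**Longest linear sequence:** 6 steps (3 → 4 → 5 → 7 → 9 → 11 → 12)

**Steps most likely to fail**

1. **Step 5.** Conjugate addition may run through the less hindered methyl-side enolate, which would reverse the order of the two bond formations. The enoate may be deprotonated at its γ-position and then deconjugate or add to itself. Addition to the β-branched acceptor may also be slow.
   - The fallback sets out from aldehyde 5 and comes back at dione 9. It fixes the C1–C2 bond beforehand as an alkene, so no choice between two enolates remains.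
   - Commercial diethyl (2-oxopropyl)phosphonate is alkylated at the carbon between phosphorus and carbonyl with 4-benzyloxybenzyl chloride (NaH, THF). This gives diethyl [1-(4-benzyloxyphenyl)-3-oxobutan-2-yl]phosphonate F1.
   - Horner–Wadsworth–Emmons reaction of F1 with 5 (NaH, THF) gives (E)-3-(4-benzyloxybenzyl)-6-(3-benzyloxyphenyl)hex-3-en-2-one F2. Its alkene geometry is of no consequence.
   - Dimethyl malonate and NaOMe in refluxing MeOH then add to the β-carbon and close the ring from the methyl ketone onto one ester (the classical dihydroresorcinol synthesis). This gives methyl 5-(4-benzyloxybenzyl)-6-[2-(3-benzyloxyphenyl)ethyl]-2,4-dioxocyclohexane-1-carboxylate F3.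
   - Saponification (aq. NaOH) followed by acidification and warming decarboxylates F3 to 9.

2. **Step 6.** O-methylation may stall after one methoxy group, the electron-rich product ring may be iodinated, or benzyl groups may be partly lost under acid.
   - The fallback sets out from 9 and comes back at 11. It separates enol etherification, dehydrogenation and the second methylation.
   - MeOH with catalytic TsOH converts 9 into enol ether 10, now isolated; methanol attacks the carbonyl remote from the benzyl group.
   - LiN(i-Pr)2 (THF, −78 °C) removes the only α'-proton, in a Stork–Danheiser-type deprotonation. PhSeBr traps the enolate on the face opposite the phenethyl chain to give rac-6-(4-benzyloxybenzyl)-5-[2-(3-benzyloxyphenyl)ethyl]-3-methoxy-6-(phenylselanyl)cyclohex-2-en-1-one F4.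
   - H2O2 (CH2Cl2, 0 °C) brings about selenoxide syn-elimination towards the cis C5–H. The ring then tautomerises to 2-(4-benzyloxybenzyl)-3-[2-(3-benzyloxyphenyl)ethyl]-5-methoxyphenol F5.
   - MeI and K2CO3 in acetone give 11.

3. **Step 3.** Over-reduction to the alcohol level may occur if the carbonyl group is released before the hydride is quenched.
   - The fallback sets out from ester 4 and comes back at aldehyde 5. It replaces the partial reduction by full reduction and re-oxidation.
   - LiAlH4 (THF, 0 °C) gives 3-(3-benzyloxyphenyl)propan-1-ol F6.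
   - Dess–Martin periodinane (CH2Cl2, rt) oxidises F6 to 5.

**Further compounds**
F1 | step 5 | diethyl [1-(4-benzyloxyphenyl)-3-oxobutan-2-yl]phosphonate (racemic) | CCOP(=O)(OCC)C(Cc1ccc(OCc2ccccc2)cc1)C(C)=O
F2 | step 5 | (E)-3-(4-benzyloxybenzyl)-6-(3-benzyloxyphenyl)hex-3-en-2-one | CC(=O)/C(Cc1ccc(OCc2ccccc2)cc1)=C/CCc1cccc(OCc2ccccc2)c1
F3 | step 5 | methyl 5-(4-benzyloxybenzyl)-6-[2-(3-benzyloxyphenyl)ethyl]-2,4-dioxocyclohexane-1-carboxylate (diastereomer mixture) | COC(=O)C1C(=O)CC(=O)C(Cc2ccc(OCc3ccccc3)cc2)C1CCc1cccc(OCc2ccccc2)c1
F4 | step 6 | rac-6-(4-benzyloxybenzyl)-5-[2-(3-benzyloxyphenyl)ethyl]-3-methoxy-6-(phenylselanyl)cyclohex-2-en-1-one (selenium trans to the phenethyl chain, one enantiomer drawn) | COC1=CC(=O)[C@@](Cc2ccc(OCc3ccccc3)cc2)([Se]c2ccccc2)[C@H](CCc2cccc(OCc3ccccc3)c2)C1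
F5 | step 6 | 2-(4-benzyloxybenzyl)-3-[2-(3-benzyloxyphenyl)ethyl]-5-methoxyphenol | COc1cc(O)c(Cc2ccc(OCc3ccccc3)cc2)c(CCc2cccc(OCc3ccccc3)c2)c1
F6 | step 3 | 3-(3-benzyloxyphenyl)propan-1-ol | OCCCc1cccc(OCc2ccccc2)c1
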